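**Plan**
- Oxane numbering: O1, C2 (aryl), C3, C4 (OH), C5, C6; side-chain carbinol C1′. Feature used: C2 (benzylic, on O1) lies β to C4 (carbinol = masked ketone) and O1–C6–C5 is a masked methyl-ketone enol, so the ring is a reduced 2-aryl-2,3-dihydro-4H-pyran-4-one (vinylogous ester O1–C6=C5–C4=O on a feruloyl C2–C3–C4 unit).
- Retrosynthesis: remove three benzyl groups; add H2 back across C5=C6 and reduce C4=O (dihydropyranone 11); cut O1–C2 (oxa-Michael) and C4–C5 (C-acylation) to give feruloyl chloride 8 and methyl ketone 4.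
- Forward: ketone 4 from O-benzyl-L-tyrosine (3 steps); acid chloride 8 from O-benzylvanillin (2 steps); one-pot union and ring closure; then carbonyl reduction, ring hydrogenation, debenzylation.
- Stereochemistry: C1′ from L-tyrosine (diazotisation with retention); C2 by a chiral Brønsted acid in the ring closure; C4 from C2 (axial hydride, 2,4-cis); C6 from C4 (hydroxyl-directed hydrogenation, H cis to OH, hence 2,6-trans).

Key step: step 6

Remark: the sense of induction of the chiral acid in step 6 cannot be predicted from the structure; the (R) acid is written and its antipode would be used if a trial run favours the (2R) epimer.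

Step 1
Reactants: 1 O-benzyl-L-tyrosine
Product: 2 (2S)-3-[4-(benzyloxy)phenyl]-2-hydroxypropanoic acid
Conditions: NaNO2, 1 M H2SO4, 1,4-dioxane, 0 °C to rt
Reagents that add atoms: water (O)
Why: Diazotisation of the α-amino acid and hydrolysis through the α-lactone (double inversion) should replace NH2 by OH with net retention, so C1′ keeps the (S) configuration of L-tyrosine.

Step 2
Reactants: 2 (2S)-3-[4-(benzyloxy)phenyl]-2-hydroxypropanoic acid
Product: 3 (2S)-2-(benzyloxy)-3-[4-(benzyloxy)phenyl]propanoic acid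
Conditions: NaH (2.2 equiv), BnBr (1.1 equiv), THF–DMF, 0 °C to rt; then aq. HCl
Reagents that add atoms: benzyl bromide (BrCc1ccccc1)
Why: Williamson etherification of the dianion should occur at the alkoxide, which is far more nucleophilic than the carboxylate, and the α-hydrogen of a carboxylate is not acidic enough to racemise.

Step 3
Reactants: 3 (2S)-2-(benzyloxy)-3-[4-(benzyloxy)phenyl]propanoic acid
Product: 4 (3S)-3-(benzyloxy)-4-[4-(benzyloxy)phenyl]butan-2-one
Conditions: MeLi (2.2 equiv), THF, −78 to 0 °C; inverse quench into cold dilute HCl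
Reagents that add atoms: methyllithium ([Li]C)
Why: Addition of methyllithium to the lithium carboxylate should stop at the gem-diolate, which gives the methyl ketone only on acidic work-up, so over-addition and epimerisation of C1′ are avoided.

Step 4
Reactants: 5 4-(benzyloxy)-3-methoxybenzaldehyde, 6 malonic acid
Product: 7 (2E)-3-[4-(benzyloxy)-3-methoxyphenyl]prop-2-enoic acid
Conditions: pyridine, piperidine (cat.), 90 °C
Reagents that add atoms: none
Why: Knoevenagel–Doebner condensation with decarboxylation should give the (E)-cinnamic acid.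

Step 5
Reactants: 7 (2E)-3-[4-(benzyloxy)-3-methoxyphenyl]prop-2-enoic acid
Product: 8 (2E)-3-[4-(benzyloxy)-3-methoxyphenyl]prop-2-enoyl chloride
Conditions: (COCl)2, DMF (cat.), CH2Cl2, 0 °C to rt; evaporate, use crude
Reagents that add atoms: oxalyl chloride (ClC(=O)C(=O)Cl)
Why: Standard acid chloride formation through the chloroiminium-activated acid; the benzyl ether and the (E)-alkene should be unaffected.

Step 6
Reactants: 4 (3S)-3-(benzyloxy)-4-[4-(benzyloxy)phenyl]butan-2-one, 8 (2E)-3-[4-(benzyloxy)-3-methoxyphenyl]prop-2-enoyl chloride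
Product: 11 (2S)-2-[4-(benzyloxy)-3-methoxyphenyl]-6-{(1S)-1-(benzyloxy)-2-[4-(benzyloxy)phenyl]ethyl}-2,3-dihydro-4H-pyran-4-one, via lithium enolate 9 (not isolated), via enolised diketone 10 (not isolated)
Conditions: LiN(SiMe3)2 (2.1 equiv), PhMe–THF, −78 °C; 8, −78 to 0 °C; HCl/dioxane (1.1 equiv), volatiles removed in vacuo; (R)-3,3′-bis(2,4,6-triisopropylphenyl)-1,1′-binaphthyl-2,2′-diyl N-(trifluoromethanesulfonyl)phosphoramide (10 mol %), PhMe, 4 Å MS, 0 to 40 °C
Reagents that add atoms: none
Why: Proposed new method: the kinetic methyl-side enolate 9 should be C-acylated by the acid chloride (the second equivalent of base removes the acidic C5–H of the diketone), and after protonation the enol 10 (O1–C6=C5–C4=O) should add through O1 to C2 of the acid-activated cinnamoyl enone and tautomerise to the vinylogous ester 11. The closest known reaction types are the one-pot synthesis of β-diketones from ketone enolates and acid chlorides, the acid-mediated cyclisation of styryl β-diketone (curcuminoid) enols to 2-aryl-2,3-dihydro-4H-pyran-4-ones, and the chiral phosphoric acid-catalysed 6-endo aza-Michael closure of 2-aminochalcones; new is the catalyst-controlled enol oxa-Michael telescoped with the acylation. The dihydropyranone ring closes in the 6-endo-trig mode. C2 is the only new stereocentre and is to be controlled by the chiral acid, expected to hold the C4 carbonyl and the enol O1–H in one chiral ion-pair pocket, while the remote C1′ centre should exert little bias (the C2 epimers are diastereomers, hence separable, and the minor one can be re-equilibrated with acid). The step needs methyl- over methine-enolisation (hindered base at −78 °C), C- over O-acylation and 1,2- over 1,4-attack (lithium enolate plus acid chloride in toluene), and closure by O1 only (the C4 oxygen cannot reach C2 in a six-membered ring).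

Step 7
Reactants: 11 (2S)-2-[4-(benzyloxy)-3-methoxyphenyl]-6-{(1S)-1-(benzyloxy)-2-[4-(benzyloxy)phenyl]ethyl}-2,3-dihydro-4H-pyran-4-one
Product: 12 (2S,4S)-2-[4-(benzyloxy)-3-methoxyphenyl]-6-{(1S)-1-(benzyloxy)-2-[4-(benzyloxy)phenyl]ethyl}-3,4-dihydro-2H-pyran-4-ol
Conditions: NaBH4, CeCl3·7H2O, MeOH–CH2Cl2, −78 °C; NaHCO3 work-up, used without acidic contact
Reagents that add atoms: none
Why: Luche 1,2-reduction; hydride should attack C4 axially on the half-chair that holds the C2 aryl pseudo-equatorial, so the new hydroxyl is pseudo-equatorial and cis to the aryl (4S).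

Step 8
Reactants: 12 (2S,4S)-2-[4-(benzyloxy)-3-methoxyphenyl]-6-{(1S)-1-(benzyloxy)-2-[4-(benzyloxy)phenyl]ethyl}-3,4-dihydro-2H-pyran-4-ol
Product: 13 (2S,4S,6S)-2-[4-(benzyloxy)-3-methoxyphenyl]-6-{(1S)-1-(benzyloxy)-2-[4-(benzyloxy)phenyl]ethyl}oxan-4-ol
Conditions: H2 (1 atm), [Ir(cod)(PCy3)(py)]PF6 (5 mol %), CH2Cl2, 0 °C to rt
Reagents that add atoms: none
Why: Hydroxyl-directed homogeneous hydrogenation of a cyclic allylic alcohol: the cationic iridium centre should bind the C4 hydroxyl and deliver H2 to C5=C6 on that face, placing H at C6 cis to OH and the side chain trans to OH and aryl (6S, 2,6-trans), which an undirected heterogeneous catalyst would not give.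

Step 9
Reactants: 13 (2S,4S,6S)-2-[4-(benzyloxy)-3-methoxyphenyl]-6-{(1S)-1-(benzyloxy)-2-[4-(benzyloxy)phenyl]ethyl}oxan-4-ol
Product: 14 (2S,4S,6S)-2-(4-hydroxy-3-methoxyphenyl)-6-[(1S)-1-hydroxy-2-(4-hydroxyphenyl)ethyl]oxan-4-ol
Conditions: H2 (1 atm), Pd/C (10 %), EtOAc–EtOH, rt; stopped at full debenzylation
Reagents that add atoms: none
Why: Hydrogenolysis of the three O-benzyl groups; the ring C2–O1 bond, a secondary benzylic ether on an electron-rich ring, is expected to survive neutral conditions at ambient pressure.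

**Compound list**
1 | O-benzyl-L-tyrosine | N[C@@H](Cc1ccc(OCc2ccccc2)cc1)C(=O)O | starting material
2 | (2S)-3-[4-(benzyloxy)phenyl]-2-hydroxypropanoic acid | OC(=O)[C@@H](O)Cc1ccc(OCc2ccccc2)cc1 | intermediate
3 | (2S)-2-(benzyloxy)-3-[4-(benzyloxy)phenyl]propanoic acid | OC(=O)[C@@H](OCc1ccccc1)Cc1ccc(OCc2ccccc2)cc1 | intermediate
4 | (3S)-3-(benzyloxy)-4-[4-(benzyloxy)phenyl]butan-2-one | CC(=O)[C@@H](OCc1ccccc1)Cc1ccc(OCc2ccccc2)cc1 | intermediate
5 | 4-(benzyloxy)-3-methoxybenzaldehyde | COc1cc(C=O)ccc1OCc1ccccc1 | starting material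
6 | malonic acid | OC(=O)CC(=O)O | starting material
7 | (2E)-3-[4-(benzyloxy)-3-methoxyphenyl]prop-2-enoic acid | COc1cc(/C=C/C(=O)O)ccc1OCc1ccccc1 | intermediate
8 | (2E)-3-[4-(benzyloxy)-3-methoxyphenyl]prop-2-enoyl chloride | COc1cc(/C=C/C(=O)Cl)ccc1OCc1ccccc1 | intermediate
9 | lithium (3S)-3-(benzyloxy)-4-[4-(benzyloxy)phenyl]but-1-en-2-olate | [Li+].C=C([O-])[C@@H](OCc1ccccc1)Cc1ccc(OCc2ccccc2)cc1 | intermediate
10 | (1E,6S)-6-(benzyloxy)-1-[4-(benzyloxy)-3-methoxyphenyl]-7-[4-(benzyloxy)phenyl]hept-1-ene-3,5-dione (present mainly as its enol) | COc1cc(/C=C/C(=O)CC(=O)[C@@H](OCc2ccccc2)Cc2ccc(OCc3ccccc3)cc2)ccc1OCc1ccccc1 | intermediate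
11 | (2S)-2-[4-(benzyloxy)-3-methoxyphenyl]-6-{(1S)-1-(benzyloxy)-2-[4-(benzyloxy)phenyl]ethyl}-2,3-dihydro-4H-pyran-4-one | COc1cc([C@@H]2CC(=O)C=C([C@@H](OCc3ccccc3)Cc3ccc(OCc4ccccc4)cc3)O2)ccc1OCc1ccccc1 | intermediate
12 | (2S,4S)-2-[4-(benzyloxy)-3-methoxyphenyl]-6-{(1S)-1-(benzyloxy)-2-[4-(benzyloxy)phenyl]ethyl}-3,4-dihydro-2H-pyran-4-ol | COc1cc([C@@H]2C[C@H](O)C=C([C@@H](OCc3ccccc3)Cc3ccc(OCc4ccccc4)cc3)O2)ccc1OCc1ccccc1 | intermediate
13 | (2S,4S,6S)-2-[4-(benzyloxy)-3-methoxyphenyl]-6-{(1S)-1-(benzyloxy)-2-[4-(benzyloxy)phenyl]ethyl}oxan-4-ol | COc1cc([C@@H]2C[C@H](O)C[C@@H]([C@@H](OCc3ccccc3)Cc3ccc(OCc4ccccc4)cc3)O2)ccc1OCc1ccccc1 | intermediate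
14 | (2S,4S,6S)-2-(4-hydroxy-3-methoxyphenyl)-6-[(1S)-1-hydroxy-2-(4-hydroxyphenyl)ethyl]oxan-4-ol | COc1cc([C@@H]2C[C@H](O)C[C@@H]([C@@H](O)Cc3ccc(O)cc3)O2)ccc1O | target

**Step count and risks**
Total steps: 9. Longest linear sequence: 7 (steps 1, 2, 3, 6, 7, 8, 9).

Step 6. What may go wrong: insufficient facial discrimination by the chiral acid at C2; erosion of any selectivity by acid-catalysed ring opening and re-closure; incomplete cyclisation because the electron-rich β-aryl enone is a weak acceptor; competing O-acylation of the enolate. Fallback (sets out from 4 and 5, returns at 11): the ring would be built by the complementary known aldol–cyclodehydration disconnection (C2–C3 and O1–C6). Claisen acetylation of 4 (LiN(SiMe3)2, toluene, then acetyl chloride) would give (5S)-5-(benzyloxy)-6-[4-(benzyloxy)phenyl]hexane-2,4-dione F1. Silylation (Me3SiCl, Et3N; then LiN(iPr)2, Me3SiCl) would give (3Z,5S)-5-(benzyloxy)-6-[4-(benzyloxy)phenyl]-2,4-bis(trimethylsilyloxy)hexa-1,3-diene F2. A Ti(OiPr)4/1,1′-bi-2-naphthol-catalysed vinylogous Mukaiyama aldol addition of F2 to aldehyde 5 (the ligand antipode that leads to the 1S carbinol), with mild acidic desilylation, would give (1S,6S)-6-(benzyloxy)-1-[4-(benzyloxy)-3-methoxyphenyl]-7-[4-(benzyloxy)phenyl]-1-hydroxyheptane-3,5-dione F3. CF3CO2H in CH2Cl2 would then condense the C2 hydroxyl onto the C6 carbonyl with loss of water to give 11, with C2 untouched.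

Step 8. What may go wrong: loss of facial control if the metal does not bind the hydroxyl (hydrogen then arrives from the open face and gives the 2,6-cis series); acid-induced ionisation or allylic transposition of the hydroxy enol ether by the cationic metal hydride; isomerisation of the allylic alcohol to the ketone. Fallback (sets out from 12, returns at 13): the hydride would be delivered intramolecularly from a silicon tether, as in the Lewis acid-promoted intramolecular hydrosilylation of β-silyloxy ketones. Silylation of 12 (iPr2SiHCl, imidazole, CH2Cl2) would give {[(2S,4S)-2-[4-(benzyloxy)-3-methoxyphenyl]-6-{(1S)-1-(benzyloxy)-2-[4-(benzyloxy)phenyl]ethyl}-3,4-dihydro-2H-pyran-4-yl]oxy}di(propan-2-yl)silane F4. CF3CO2H (1.1 equiv, CH2Cl2, −78 °C) should protonate C5, and the C6 oxocarbenium ion would take hydride from silicon through a six-membered arrangement on the face of the C4 oxygen, giving the (2S,4S,6S)-oxan-4-yl diisopropylsilyl trifluoroacetate F5. Methanolysis (K2CO3, MeOH) would free the C4 hydroxyl and give 13.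

Step 9. What may go wrong: over-reduction by hydrogenolytic cleavage of the benzylic ring bond C2–O1 while the slower secondary benzyl ether at C1′ is still being removed. Fallback (sets out from 13, returns at 14): electron-transfer debenzylation with lithium 4,4′-di-tert-butylbiphenylide in THF at −78 °C. The aryl benzyl ethers should cleave first, and the resulting phenoxide makes the C2 aryl ring too electron-rich to accept an electron, which protects C2–O1. This fallback makes no new compound (F0).

Further compounds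
F1 | step 6 | (5S)-5-(benzyloxy)-6-[4-(benzyloxy)phenyl]hexane-2,4-dione | CC(=O)CC(=O)[C@@H](OCc1ccccc1)Cc1ccc(OCc2ccccc2)cc1
F2 | step 6 | (3Z,5S)-5-(benzyloxy)-6-[4-(benzyloxy)phenyl]-2,4-bis(trimethylsilyloxy)hexa-1,3-diene | C=C(O[Si](C)(C)C)/C=C(\O[Si](C)(C)C)[C@@H](OCc1ccccc1)Cc1ccc(OCc2ccccc2)cc1
F3 | step 6 | (1S,6S)-6-(benzyloxy)-1-[4-(benzyloxy)-3-methoxyphenyl]-7-[4-(benzyloxy)phenyl]-1-hydroxyheptane-3,5-dione | COc1cc([C@@H](O)CC(=O)CC(=O)[C@@H](OCc2ccccc2)Cc2ccc(OCc3ccccc3)cc2)ccc1OCc1ccccc1
F4 | step 8 | {[(2S,4S)-2-[4-(benzyloxy)-3-methoxyphenyl]-6-{(1S)-1-(benzyloxy)-2-[4-(benzyloxy)phenyl]ethyl}-3,4-dihydro-2H-pyran-4-yl]oxy}di(propan-2-yl)silane | COc1cc([C@@H]2C[C@H](O[SiH](C(C)C)C(C)C)C=C([C@@H](OCc3ccccc3)Cc3ccc(OCc4ccccc4)cc3)O2)ccc1OCc1ccccc1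
F5 | step 8 | (2S,4S,6S)-2-[4-(benzyloxy)-3-methoxyphenyl]-6-{(1S)-1-(benzyloxy)-2-[4-(benzyloxy)phenyl]ethyl}oxan-4-yl diisopropylsilyl trifluoroacetate | COc1cc([C@@H]2C[C@H](O[Si](OC(=O)C(F)(F)F)(C(C)C)C(C)C)C[C@@H]([C@@H](OCc3ccccc3)Cc3ccc(OCc4ccccc4)cc3)O2)ccc1OCc1ccccc1
F0 | step 9 | none | none
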